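## Structural features

The target is a 2-O-alkylglycerol: an achiral propane-1,3-diol whose secondary oxygen carries an unbranched eight-carbon chain. The chain ends at carbon a of a cyclohexane (ring A: a, b, c, d, e, f, with f the methylene between a and e). Ring A is fused through bond d–e to a linear ladder of three cyclobutanes: ring B (d, e, g, k), ring C (g, h, j, k) and ring D (h, i, i′, j), with g bonded to e and h, k to d and j, i to h, and i′ to j. All fusions are cis and neighbouring rings lie anti, so the six contiguous methine stereocentres d, e, g, k, h and j form a cis,anti,cis,anti,cis staircase. The seventh stereocentre, a, is separated from e by f, is S, and carries the chain cis to the ring B bonds. The bicyclo[2.2.0]hexane units are the fragile part: they cleave on heating well below 200 °C and are endangered by radical centres on the ladder, strong Lewis acids and inserting transition metals; the free 1,3-diol has to be masked against acylating and organometallic reagents. The real difficulty is the relation between the ladder and the remote centre a, because a finished ladder does not distinguish the two faces or the two ends of ring A. The key step uses the terminal position of ring D: i and i′ are bonded only to each other and to h and j, so a two-carbon ketene unit added across an h=j double bond of ring C completes the ladder, and the fold of rings B and C dictates the anti arrangement.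

## Logic of the disconnections

28 ⇒ 27. Only the two C–O bonds from the ketal carbon to the primary oxygens are added. A free diol would consume acyl halides, hydrides and organomagnesium reagents; a ketal without an acetal hydrogen offers no weak C–H bond to sensitisers or radicals. The demand is a final hydrolysis mild enough for the ladder.

27 ⇒ 25 ⇒ 24. A carbonyl is placed on i and two chlorines on i′. No atom of the skeleton changes, but ring D becomes the retron of a ketene cycloaddition. The forward steps must remove halogen and oxygen without heat, acid or a radical on the ladder, which points to metal reduction and a room-temperature hydrazone reduction.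

24 ⇒ 21 + 23. Bonds h–i and j–i′ are cut. Ring D shares only h–j with the rest, so this removes one ring, two C–C bonds and two stereocentres at once and leaves a two-carbon unit, 23, made in the flask from 22. The forward step needs a thermal [2+2] addition to a strained cis-alkene on its convex face only, tolerance of the ketal, and no regiocontrol.

21 ⇒ 20 ⇒ 19 ⇒ 17 + 18. The h=j double bond is traced to two cis carboxyl groups, then bonds g–h and k–j are cut. 18 acts as a two-carbon alkyne equivalent, and the problem shrinks to a bicyclic cyclobutene. The cycloaddition must go to the face of ring B remote from ring A, and the bis-decarboxylation must tolerate a strained product.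

17 ⇒ 16 ⇒ 15 ⇒ 14 ⇒ 13. In ring B the bond between one fusion carbon and its sp2 neighbour is cut and that fusion carbon is joined to the other sp2 carbon, giving a cyclopropane with an exocyclic carbene carbon. A single carbon can be delivered to one face of a cyclohexene by a tether, a two-carbon unit cannot, so the stereochemical problem becomes facial delivery of one carbon. The carbene must ring-expand, not fragment or insert, which calls for aprotic generation and no hydroxyl nearby.

13 ⇒ 8 + 12, and 12 ⇒ 11 ⇒ 9 + 10. The chain is cut between its first and second carbon counted from a, then at the ether C–O bond. This separates the chiral carbocycle from an achiral C7 ether; the first chain carbon is the carboxyl carbon of 1. The coupling is sp3–sp3 in the presence of an ester, so it is placed before the carbene step and run under copper catalysis at low temperature.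

8 ⇒ 7 ⇒ 6 ⇒ 5. After functional group interchange at the CH2 group on a, the ester C–O bond is re-formed to a bridged lactone, and the two cyclopropane bonds from the exocyclic-ester carbon to d and e are cut. The lactone is the trace of a tether from the CH2O group on a, which forces the new carbon onto the face cis to the future chain, so three stereocentres derive from one. Closure of a bridged seven-membered lactone must beat C–H insertion and carbene dimerisation.

5 ⇒ 4 ⇒ 2 + 3 ⇒ 1. The ester C–O bond and the diazo group are removed, and the primary alcohol is traced to the acid. All chirality then comes from 1, whose centre is never made acidic or ionised.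

## Other disconnections considered

Alternative 1: The cut removes the two ring A bonds c–d and f–e, so ring A leaves as a four-carbon diene. In the forward direction buta-1,3-diene A2 would add under high pressure to one of the two equivalent cyclobutene bonds of anti-tricyclo[4.2.0.0(2,5)]octa-3,7-diene A1 to give the meso diene A3. In its favour, one pericyclic step puts ring A on a ladder that already holds rings B, C and D with all six fusion centres. On step count to the carbon skeleton this is better than the chosen plan. On mechanism it is the equal of the chosen key step: both are thermal, concerted and exo on a folded bicyclo[2.2.0]hexene. Against it here: A1 is strained, thermally labile and not commercial; mono-addition must be enforced; and an unactivated dienophile needs pressure. More seriously, A3 is meso and has no handle at a. The chain, its cis relation to ring B and the absolute configuration would all depend on one enantioselective functionalisation of the ring A alkene, on its more hindered face, beside a more reactive ring D cyclobutene. The chosen plan is longer but takes carbon a and its configuration from 1 and fixes the cis relation with a tether.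

Alternative 2: The cut is the g–k bond shared by rings B and C. Forward, irradiation of cis-1,2-dihydrophthalic anhydride A4 would close the diene termini in a disrotatory four-electron electrocyclisation to the exo anhydride A5. In its favour, two four-membered rings and the ring C double bond arise in one step. The exo anhydride places the future ring A anti to ring C. The cyclobutene of A5 is the kind of acceptor the ketene annulation needs, so for ring D it equals the chosen plan. For rings B and C it is shorter than steps 4 to 13, which is better. Against it, ring A must be grown from the two anhydride carbons by a four-carbon annulation that also creates centre a, remote from any control element. A5 is meso; enantioselective anhydride opening is a dependable reaction type, but it must be followed by a diastereoselective step for a. The strained alkene also has to survive that sequence. Overall it trades the uncertain steps 4 and 13 for a long and weakly controlled construction of ring A, so total step economy is unlikely to be better.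

Alternative 3: The cut removes the two ring C bonds g–h and k–j. Forward, a copper-templated [2+2] photocycloaddition under short-wavelength light would join the cyclobutene bond of cis-bicyclo[4.2.0]octa-3,7-diene A6 with cyclobutene A7 to give the meso ladderane A8. In its favour, it is the most convergent option and the cis,anti,cis outcome is typical of templated photocycloadditions, so on anti selectivity it equals the chosen plan. Ring D arrives saturated, so nothing corresponding to steps 15 and 16 is needed, which is better. Against it, a crossed reaction of two similar strained alkenes should also give both homodimers, A7 is a gas, and the cyclohexene bond of A6 competes for the template. A8 is again meso and lacks the chain, so the desymmetrisation problem of alternative 1 returns. The chosen plan uses a thermal, polar cycloaddition with a defined cross partner and has centre a in place from the start.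

Key step: step 14

Remarks on the chemistry. The stereodescriptors of 1, 21, 24 and 28 are mutually consistent: the same cis,anti,cis(,anti,cis) ladder, chain cis to ring B, and the S centre of 1 mapping onto a without change. 19 is drawn as the exo anhydride and 24 to 26 as the regioisomer with the carbonyl on i; the endo anhydride and the i′ carbonyl isomer converge at 21 and 27. C=N geometry in 26 is not defined. 7 is drawn as the endo ester; its C7 epimer would converge at 17.

Step 1
Reactants: 1 (S)-cyclohex-3-ene-1-carboxylic acid
Product: 2 [(1S)-cyclohex-3-en-1-yl]methanol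
Conditions: LiAlH4, THF, 0 °C to 23 °C
Reagents that add atoms: none
Why: Hydride reduction of a carboxylic acid to the primary alcohol; the isolated alkene is inert, and the stereocentre, no longer alpha to a carbonyl, cannot epimerise.

Step 2
Reactants: 2 [(1S)-cyclohex-3-en-1-yl]methanol; 3 bromoacetyl bromide
Product: 4 [(1S)-cyclohex-3-en-1-yl]methyl 2-bromoacetate
Conditions: NaHCO3, MeCN, 0 °C
Reagents that add atoms: none
Why: O-Acylation of a primary alcohol by an acyl bromide under bicarbonate buffering; no stereocentre is involved.

Step 3
Reactants: 4 [(1S)-cyclohex-3-en-1-yl]methyl 2-bromoacetate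
Product: 5 [(1S)-cyclohex-3-en-1-yl]methyl 2-diazoacetate
Conditions: TsNHNHTs, DBU, THF, 0 °C
Reagents that add atoms: N,N'-ditosylhydrazine, Cc1ccc(cc1)S(=O)(=O)NNS(=O)(=O)c1ccc(C)cc1
Why: Diazoacetate formation from a bromoacetate: N-alkylation of the bis-sulfonylhydrazine, then base-induced loss of two sulfinate groups, gives the diazo ester under mild conditions.

Step 4
Reactants: 5 [(1S)-cyclohex-3-en-1-yl]methyl 2-diazoacetate
Product: 6 bridged cyclopropane lactone (ε-lactone joining the endo C7 carbonyl of a bicyclo[4.1.0]heptane to the CH2O group on C3; cyclopropane cis to that group)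
Conditions: Cu(MeCN)4PF6 (5 mol %), CH2Cl2, reflux, syringe-pump addition over 12 h (final 5 mM)
Reagents that add atoms: none
Why: Intramolecular carbenoid cyclopropanation of an alkenyl diazoacetate: the tether holds the copper carbene over the ring face that carries the CH2O group (axial conformer), so both new bonds to the former alkene carbons form cis to that group and the carbonyl is necessarily endo on C7. Monovalent copper is chosen because it favours cyclopropanation over insertion into the tertiary C–H bond, and slow addition suppresses carbene dimerisation.

Step 5
Reactants: 6 bridged cyclopropane lactone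
Product: 7 methyl (3S)-3-(hydroxymethyl)bicyclo[4.1.0]heptane-7-carboxylate (7-endo ester; cyclopropane cis to CH2OH)
Conditions: K2CO3 (cat.), MeOH, 0 °C to 23 °C; NH4Cl quench; used without delay
Reagents that add atoms: methanol, CO
Why: Base-catalysed transesterification should open the strained bridged seven-membered lactone to the methyl ester and free the primary alcohol; mild carbonate is not expected to epimerise the cyclopropane carbon.

Step 6
Reactants: 7 methyl (3S)-3-(hydroxymethyl)bicyclo[4.1.0]heptane-7-carboxylate
Product: 8 methyl (3S)-3-(iodomethyl)bicyclo[4.1.0]heptane-7-carboxylate (same relative configuration)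
Conditions: I2, PPh3, imidazole, CH2Cl2, 0 °C to 23 °C
Reagents that add atoms: iodine, II
Why: Appel-type iodination of a primary alcohol (SN2 at CH2, no stereocentre touched) gives an electrophile reactive enough to couple at low temperature, where the ester is spared.

Step 7
Reactants: 9 2,2-dimethyl-1,3-dioxan-5-ol; 10 1,7-dibromoheptane
Product: 11 5-[(7-bromoheptyl)oxy]-2,2-dimethyl-1,3-dioxane
Conditions: NaH, DMF, 0 °C; then 10 (3 equiv), 23 °C
Reagents that add atoms: none
Why: Williamson ether synthesis at a primary bromide; the excess of dibromide limits double alkylation.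

Step 8
Reactants: 8 methyl (3S)-3-(iodomethyl)bicyclo[4.1.0]heptane-7-carboxylate; 11 5-[(7-bromoheptyl)oxy]-2,2-dimethyl-1,3-dioxane
Product: 13 methyl (3S)-3-{8-[(2,2-dimethyl-1,3-dioxan-5-yl)oxy]octyl}bicyclo[4.1.0]heptane-7-carboxylate, via Grignard reagent 12 (not isolated)
Conditions: 11, Mg, THF, 40 °C; then 8, Li2CuCl4 (3 mol %), THF–NMP, −20 °C to 0 °C
Reagents that add atoms: none
Why: Copper-catalysed alkyl–alkyl coupling of a primary Grignard reagent with a primary iodide; at −20 °C the cuprate substitution should outrun addition to the hindered methyl ester, and the ketal and ether are inert to the organomagnesium.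

Step 9
Reactants: 13 methyl (3S)-3-{8-[(2,2-dimethyl-1,3-dioxan-5-yl)oxy]octyl}bicyclo[4.1.0]heptane-7-carboxylate
Product: 14 (3S)-3-{8-[(2,2-dimethyl-1,3-dioxan-5-yl)oxy]octyl}bicyclo[4.1.0]heptane-7-carbaldehyde (same configuration)
Conditions: i-Bu2AlH (1.1 equiv), CH2Cl2, −78 °C; MeOH, then aq. potassium sodium tartrate
Reagents that add atoms: none
Why: Partial reduction of a methyl ester through the aluminium hemiacetal, which is stable at −78 °C; ketal and cyclopropane are untouched.

Step 10
Reactants: 14 (3S)-3-{8-[(2,2-dimethyl-1,3-dioxan-5-yl)oxy]octyl}bicyclo[4.1.0]heptane-7-carbaldehyde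
Product: 15 (E)-N-tosylhydrazone of 14
Conditions: TsNHNH2, MeOH, 23 °C
Reagents that add atoms: 4-methylbenzenesulfonohydrazide, Cc1ccc(cc1)S(=O)(=O)NN
Why: Condensation of an aldehyde with a sulfonyl hydrazide under neutral conditions that leave the ketal intact.

Step 11
Reactants: 15 (E)-N-tosylhydrazone of 14
Product: 17 5-({8-[(3S)-cis-bicyclo[4.2.0]oct-7-en-3-yl]octyl}oxy)-2,2-dimethyl-1,3-dioxane (chain cis to the cyclobutene), via diazoalkane 16 (not isolated)
Conditions: NaH (1.05 equiv), diglyme, 23 °C; then 150 °C
Reagents that add atoms: none
Why: Aprotic Bamford–Stevens reaction: the sodium salt loses sulfinate to diazoalkane 16, which loses N2 to a cyclopropylcarbene; a ring bond then migrates to the carbene carbon (cyclopropylcarbene to cyclobutene ring expansion), known for bicyclo[4.1.0]heptane-7-carbaldehyde hydrazones. The migrating fusion carbon keeps its configuration, so the cyclobutene is cis-fused on the face where the cyclopropane sat, cis to the chain, and C7 loses its stereochemistry.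

Step 12
Reactants: 17 5-({8-[(3S)-cis-bicyclo[4.2.0]oct-7-en-3-yl]octyl}oxy)-2,2-dimethyl-1,3-dioxane; 18 maleic anhydride
Product: 19 cis,anti,cis-tricyclo[6.2.0.0(2,7)]decane-9,10-dicarboxylic anhydride carrying the chain at C4 (exo anhydride)
Conditions: 18 (3 equiv), PhCOMe (sensitiser), MeCN, hν (350 nm, Pyrex), 10 °C
Reagents that add atoms: none
Why: Triplet-sensitised [2+2] photocycloaddition of an enedione-type partner to a strained cis-cyclobutene; attack on the convex face, away from ring A, sets g and k cis to each other and anti to ring A, and the cyclic anhydride keeps the carboxyl carbons cis. The ketal has no acetal hydrogen, and the excess of 18 should outcompete hydrogen abstraction at the ether positions.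

Step 13
Reactants: 19 photoadduct anhydride
Product: 21 5-({8-[(4S)-cis,anti,cis-tricyclo[6.2.0.0(2,7)]dec-9-en-4-yl]octyl}oxy)-2,2-dimethyl-1,3-dioxane (chain cis to ring B), via diacid 20 (not isolated)
Conditions: H2O, pyridine, 23 °C; then Pb(OAc)4, O2, pyridine, 60 °C
Reagents that add atoms: none
Why: Oxidative bis-decarboxylation of a vicinal cis-diacid by tetravalent lead is a classical route to strained cyclobutenes, including bicyclo[2.2.0]hex-2-enes; the basic medium protects the ketal and no stereocentre of the ring system is touched.

Step 14
Reactants: 21 tricyclic cyclobutene; 22 trichloroacetyl chloride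
Product: 24 ring D dichlorocyclobutanone (carbonyl on i shown), via dichloroketene 23 (not isolated)
Conditions: Zn(Cu), Et2O–DME, slow addition of 22, ultrasound, 15–20 °C
Reagents that add atoms: none
Why: Thermal ketene–alkene [2+2] cycloaddition: zinc reduces 22 to dichloroketene 23, whose electrophilic central carbon is attacked by the strain-raised HOMO of the ring C double bond in a concerted, asynchronous, orthogonal approach (suprafacial on the alkene, antarafacial on the ketene). The closest known reaction type is the dichloroketene annulation of unactivated cis-cycloalkenes such as cyclopentene and norbornene. Ring D closes by intermolecular cycloaddition, bonds h–i and j–i′ forming in the same step, so no separate cyclisation is needed. The new stereocentres h and j are cis because addition is suprafacial on a cis-alkene held in a four-membered ring. Both are anti to ring B because only the convex face of the bicyclo[2.2.0]hexene is open, the concave face being covered by ring B. The step needs face selectivity and chemoselectivity but no regioselectivity, since both ketene orientations converge in step 16. DME binds the ZnCl2 formed, which should protect the ketal and the strained alkene, and the thermal conditions avoid irradiating the ladder.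

Step 15
Reactants: 24 ring D dichlorocyclobutanone
Product: 25 ring D cyclobutanone
Conditions: Zn(Cu), NH4Cl, MeOH, 23 °C
Reagents that add atoms: none
Why: Reductive dechlorination of an alpha,alpha-dichloroketone by zinc through the zinc enolate, protonated by ammonium; the near-neutral medium spares the ketal, and the alpha fusion centre cannot invert because a trans-fused bicyclo[2.2.0]hexane is inaccessible.

Step 16
Reactants: 25 ring D cyclobutanone
Product: 27 ladderane acetonide 5-({8-[(10S)-cis,anti,cis,anti,cis-tetracyclo[6.4.0.0(2,7).0(3,6)]dodecan-10-yl]octyl}oxy)-2,2-dimethyl-1,3-dioxane, via N-silyl hydrazone 26 (not isolated)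
Conditions: (TBSNH)2, Sc(OTf)3 (0.1 mol %), CHCl3, 23 °C; evaporate; KOtBu, t-BuOH, DMSO, 23 °C
Reagents that add atoms: none
Why: Low-temperature Wolff–Kishner reduction: the N-silyl hydrazone forms under trace Lewis acid, and tert-butoxide in DMSO desilylates it and drives diazene anion formation, N2 loss and protonation at 23 °C. This is far below the temperature at which bicyclo[2.2.0]hexane units cleave, and no radical is placed on the ladder.

Step 17
Reactants: 27 ladderane acetonide
Product: 28 2-({8-[(10S)-cis,anti,cis,anti,cis-tetracyclo[6.4.0.0(2,7).0(3,6)]dodecan-10-yl]octyl}oxy)propane-1,3-diol (CNP0193334.1)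
Conditions: 1 M HCl, THF–H2O, 23 °C
Reagents that add atoms: none
Why: Acid-catalysed hydrolysis of the isopropylidene ketal; the saturated ladder and the dialkyl ether are stable to dilute aqueous acid at room temperature.

Compound list

1 | (S)-cyclohex-3-ene-1-carboxylic acid | OC(=O)[C@H]1CCC=CC1 | starting material
2 | [(1S)-cyclohex-3-en-1-yl]methanol | OC[C@H]1CCC=CC1 | intermediate
3 | bromoacetyl bromide | BrCC(Br)=O | starting material
4 | [(1S)-cyclohex-3-en-1-yl]methyl 2-bromoacetate | BrCC(=O)OC[C@H]1CCC=CC1 | intermediate
5 | [(1S)-cyclohex-3-en-1-yl]methyl 2-diazoacetate | [N-]=[N+]=CC(=O)OC[C@H]1CCC=CC1 | intermediate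
6 | bridged cyclopropane lactone (endo C7 carbonyl, cyclopropane cis to the CH2O bridge) | O=C1OC[C@H]2CC[C@@H]3[C@H](C2)[C@H]13 | intermediate
7 | methyl (3S)-3-(hydroxymethyl)bicyclo[4.1.0]heptane-7-carboxylate, 7-endo, cyclopropane cis to CH2OH | OC[C@H]1CC[C@@H]2[C@H](C1)[C@@H]2C(=O)OC | intermediate
8 | methyl (3S)-3-(iodomethyl)bicyclo[4.1.0]heptane-7-carboxylate, same configuration | IC[C@H]1CC[C@@H]2[C@H](C1)[C@@H]2C(=O)OC | intermediate
9 | 2,2-dimethyl-1,3-dioxan-5-ol | CC1(C)OCC(O)CO1 | starting material
10 | 1,7-dibromoheptane | BrCCCCCCCBr | starting material
11 | 5-[(7-bromoheptyl)oxy]-2,2-dimethyl-1,3-dioxane | CC1(C)OCC(CO1)OCCCCCCCBr | intermediate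
12 | {7-[(2,2-dimethyl-1,3-dioxan-5-yl)oxy]heptyl}magnesium bromide | CC1(C)OCC(CO1)OCCCCCCC[Mg]Br | intermediate
13 | methyl (3S)-3-{8-[(2,2-dimethyl-1,3-dioxan-5-yl)oxy]octyl}bicyclo[4.1.0]heptane-7-carboxylate, 7-endo, cyclopropane cis to the chain | CC1(C)OCC(CO1)OCCCCCCCC[C@H]2CC[C@@H]3[C@H](C2)[C@@H]3C(=O)OC | intermediate
14 | (3S)-3-{8-[(2,2-dimethyl-1,3-dioxan-5-yl)oxy]octyl}bicyclo[4.1.0]heptane-7-carbaldehyde, same configuration | CC1(C)OCC(CO1)OCCCCCCCC[C@H]2CC[C@@H]3[C@H](C2)[C@@H]3C=O | intermediate
15 | (E)-N-tosylhydrazone of 14 | CC1(C)OCC(CO1)OCCCCCCCC[C@H]2CC[C@@H]3[C@H](C2)[C@@H]3/C=N/NS(=O)(=O)c1ccc(C)cc1 | intermediate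
16 | 7-(diazomethyl) analogue of 14 | CC1(C)OCC(CO1)OCCCCCCCC[C@H]2CC[C@@H]3[C@H](C2)[C@@H]3C=[N+]=[N-] | intermediate
17 | 5-({8-[(3S)-cis-bicyclo[4.2.0]oct-7-en-3-yl]octyl}oxy)-2,2-dimethyl-1,3-dioxane, chain cis to the cyclobutene | CC1(C)OCC(CO1)OCCCCCCCC[C@H]2CC[C@@H]3[C@H](C2)C=C3 | intermediate
18 | maleic anhydride | O=C1OC(=O)C=C1 | starting material
19 | cis,anti,cis-tricyclo[6.2.0.0(2,7)]decane-9,10-dicarboxylic anhydride with the chain at C4, exo anhydride | CC1(C)OCC(CO1)OCCCCCCCC[C@H]2CC[C@@H]3[C@H](C2)[C@H]2[C@@H]4C(=O)OC(=O)[C@@H]4[C@@H]32 | intermediate
20 | corresponding cis-9,10-dicarboxylic acid | CC1(C)OCC(CO1)OCCCCCCCC[C@H]2CC[C@@H]3[C@H](C2)[C@H]2[C@H](C(O)=O)[C@H](C(O)=O)[C@@H]32 | intermediate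
21 | 5-({8-[(4S)-cis,anti,cis-tricyclo[6.2.0.0(2,7)]dec-9-en-4-yl]octyl}oxy)-2,2-dimethyl-1,3-dioxane, chain cis to ring B | CC1(C)OCC(CO1)OCCCCCCCC[C@H]2CC[C@@H]3[C@H](C2)[C@H]2C=C[C@@H]32 | intermediate
22 | trichloroacetyl chloride | ClC(Cl)(Cl)C(Cl)=O | starting material
23 | dichloroketene | O=C=C(Cl)Cl | intermediate
24 | protected ladderane with ring D as 2,2-dichlorocyclobutanone (carbonyl on i) | CC1(C)OCC(CO1)OCCCCCCCC[C@H]2CC[C@@H]3[C@H](C2)[C@H]2[C@@H]4C(=O)C(Cl)(Cl)[C@@H]4[C@@H]32 | intermediate
25 | protected ladderane with ring D as cyclobutanone | CC1(C)OCC(CO1)OCCCCCCCC[C@H]2CC[C@@H]3[C@H](C2)[C@H]2[C@@H]4C(=O)C[C@@H]4[C@@H]32 | intermediate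
26 | N-(tert-butyldimethylsilyl)hydrazone of 25 (C=N geometry not defined) | CC1(C)OCC(CO1)OCCCCCCCC[C@H]2CC[C@@H]3[C@H](C2)[C@H]2[C@@H]4C(=NN[Si](C)(C)C(C)(C)C)C[C@@H]4[C@@H]32 | intermediate
27 | ladderane acetonide (cis,anti,cis,anti,cis; chain cis to ring B; S at a) | CC1(C)OCC(CO1)OCCCCCCCC[C@H]2CC[C@@H]3[C@H](C2)[C@H]2[C@@H]4CC[C@@H]4[C@@H]32 | intermediate
28 | 2-({8-[(10S)-cis,anti,cis,anti,cis-tetracyclo[6.4.0.0(2,7).0(3,6)]dodecan-10-yl]octyl}oxy)propane-1,3-diol | OCC(CO)OCCCCCCCC[C@H]1CC[C@@H]2[C@H](C1)[C@H]1[C@@H]3CC[C@@H]3[C@@H]21 | target

Step count and least certain steps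

Total: 17 steps. Longest linear sequence: 16 steps (1 to 28 through steps 1–6 and 8–17); step 7 is a one-step side branch.

Step 14 (key step). The most likely failure is slow cycloaddition: dichloroketene may oligomerise faster than it adds to a cis-disubstituted cyclobutene, an acceptor class with little precedent. A second danger is Lewis-acid damage, either loss of the ketal through ZnCl2 and acid chloride or acid-induced opening of the strained alkene. Fallback: set out from 21 and build ring D photochemically. Sensitised cycloaddition of 18 as in step 12 would give the ring D anhydride F1. Hydrolysis in wet pyridine to the diacid F2 and bis-decarboxylation with Pb(OAc)4 would give the ladderene F3. Diimide, generated at room temperature from 2-nitrobenzenesulfonohydrazide and Et3N, would saturate the strained double bond from its open face and return to the route at 27, bypassing steps 15 and 16.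

Step 4. Closure of the bridged seven-membered lactone needs the axial conformer and an s-trans ester. The carbenoid may therefore insert into the tertiary C–H bond at the chain-bearing carbon (five-membered lactone) or dimerise. Fallback: set out from 2 and deliver ring B by a tethered ketene. Alkylation of the alkoxide of 2 (NaH) with bromoacetic acid would give the alkoxyacetic acid F4. Oxalyl chloride would give acid chloride F5, and Et3N in refluxing toluene under high dilution would give alkoxyketene F6. F6 can reach the ring alkene only on the tether face and should close to the oxa-bridged cyclobutanone F7. SmI2 (divalent samarium) in THF–MeOH would cleave the alpha C–O bond to hydroxy ketone F8. TsNHNH2 would give hydrazone F9, and a Shapiro reaction with excess LiN(i-Pr)2 would give the cis-fused cyclobutene alcohol F10. Tosylation to F11 and the copper-catalysed coupling of step 8 with 12 would return to the route at 17, bypassing steps 3 to 11.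

Step 13. Bis-decarboxylations that form strained cyclobutenes tend to stop at mono-decarboxylation or acetoxylation, and tetravalent lead may oxidise the product further. The photochemical step 12 that feeds it carries a smaller risk of hydrogen abstraction at the ether positions. Fallback: set out from 17 and build ring C thermally. A dichloroketene annulation under the conditions of step 14 would give F12, and Zn(Cu)/NH4Cl would give cyclobutanone F13. NaBH4 would give alcohol F14 and MsCl/Et3N the mesylate F15. KOtBu in DMSO at 23 °C would eliminate toward the methylene, since a double bond at the ring fusion is unattainable, and return to the route at 21.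

Further compounds

F1 | step 14 | ring D exo anhydride from 21 and 18 | CC1(C)OCC(CO1)OCCCCCCCC[C@H]2CC[C@@H]3[C@H](C2)[C@H]2[C@@H]4[C@H]5C(=O)OC(=O)[C@H]5[C@@H]4[C@@H]32
F2 | step 14 | corresponding ring D cis-diacid | CC1(C)OCC(CO1)OCCCCCCCC[C@H]2CC[C@@H]3[C@H](C2)[C@H]2[C@@H]4[C@@H](C(O)=O)[C@@H](C(O)=O)[C@@H]4[C@@H]32
F3 | step 14 | protected ladderene with a ring D double bond | CC1(C)OCC(CO1)OCCCCCCCC[C@H]2CC[C@@H]3[C@H](C2)[C@H]2[C@@H]4C=C[C@@H]4[C@@H]32
F4 | step 4 | {[(1S)-cyclohex-3-en-1-yl]methoxy}acetic acid | OC(=O)COC[C@H]1CCC=CC1
F5 | step 4 | {[(1S)-cyclohex-3-en-1-yl]methoxy}acetyl chloride | ClC(=O)COC[C@H]1CCC=CC1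
F6 | step 4 | {[(1S)-cyclohex-3-en-1-yl]methoxy}ketene | O=C=COC[C@H]1CCC=CC1
F7 | step 4 | oxa-bridged tricyclic cyclobutanone (ether oxygen on the cyclobutanone alpha carbon, four-membered ring cis to the CH2O bridge) | O=C1[C@H]2OC[C@H]3CC[C@@H]1[C@@H]2C3
F8 | step 4 | all-cis 3-(hydroxymethyl)bicyclo[4.2.0]octan-7-one | OC[C@H]1CC[C@@H]2[C@H](C1)CC2=O
F9 | step 4 | N-tosylhydrazone of F8 (C=N geometry not defined) | OC[C@H]1CC[C@@H]2[C@H](C1)CC2=NNS(=O)(=O)c1ccc(C)cc1
F10 | step 4 | [(3S)-cis-bicyclo[4.2.0]oct-7-en-3-yl]methanol, CH2OH cis to the cyclobutene | OC[C@H]1CC[C@@H]2[C@H](C1)C=C2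
F11 | step 4 | 4-methylbenzenesulfonate of F10 | Cc1ccc(cc1)S(=O)(=O)OC[C@H]2CC[C@@H]3[C@H](C2)C=C3
F12 | step 13 | ring C 2,2-dichlorocyclobutanone from 17 (one regioisomer) | CC1(C)OCC(CO1)OCCCCCCCC[C@H]2CC[C@@H]3[C@H](C2)[C@H]2C(=O)C(Cl)(Cl)[C@@H]32
F13 | step 13 | ring C cyclobutanone | CC1(C)OCC(CO1)OCCCCCCCC[C@H]2CC[C@@H]3[C@H](C2)[C@H]2C(=O)C[C@@H]32
F14 | step 13 | ring C cyclobutanol (carbinol configuration not defined) | CC1(C)OCC(CO1)OCCCCCCCC[C@H]2CC[C@@H]3[C@H](C2)[C@H]2C(O)C[C@@H]32
F15 | step 13 | methanesulfonate of F14 | CC1(C)OCC(CO1)OCCCCCCCC[C@H]2CC[C@@H]3[C@H](C2)[C@H]2C(OS(C)(=O)=O)C[C@@H]32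
A1 | alternative 1 | anti-tricyclo[4.2.0.0(2,5)]octa-3,7-diene | C1=C[C@H]2[C@@H]3C=C[C@@H]3[C@@H]12
A2 | alternative 1 | buta-1,3-diene | C=CC=C
A3 | alternative 1 | meso tetracyclic diene with ring A and ring D double bonds | C1=CC[C@@H]2[C@H](C1)[C@H]1[C@@H]3C=C[C@@H]3[C@@H]21
A4 | alternative 2 | cis-1,2-dihydrophthalic anhydride | O=C1OC(=O)[C@@H]2C=CC=C[C@H]12
A5 | alternative 2 | exo-bicyclo[2.2.0]hex-5-ene-2,3-dicarboxylic anhydride (meso) | O=C1OC(=O)[C@@H]2[C@H]1[C@H]3C=C[C@@H]23
A6 | alternative 3 | cis-bicyclo[4.2.0]octa-3,7-diene (meso) | C1=CC[C@@H]2[C@H](C1)C=C2
A7 | alternative 3 | cyclobutene | C1=CCC1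
A8 | alternative 3 | meso tetracyclic [3]-ladderane with a ring A double bond | C1=CC[C@@H]2[C@H](C1)[C@H]1[C@@H]3CC[C@@H]3[C@@H]21
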